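## Retrosynthetic overview
1. The target hydroxy acid comes from saponification, as the last step, of the matching (S)-3-butyl-7-aryloxy-5-hydroxyphthalide. The lactone serves as the storage form of the acid/carbinol pair.
2. The usual Ullmann or SNAr coupling plus ketone reduction is avoided. The benzoate ring is built on the ether oxygen by an Alder–Rickert benzannulation: Diels–Alder, then retro-Diels–Alder loss of isobutene. The partners are a 1-aryloxy-3-silyloxycyclohexa-1,3-diene and an (S)-4-silyloxyoct-2-ynoate, and all four ring substituents arrive in this one step.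
3. The "diaryl ether" C–O bond is made earlier as a vinylogous ester, by metal-free addition–elimination of the hindered pentyl-ring phenol on the β-chloroenone of dimedone.
4. The single stereocentre is set at the start of the short branch by catalytic asymmetric addition of methyl propiolate to pentanal. It is only carried along afterwards.
5. Ring order: the pentyl ring is bought as olivetol, with its third oxygen added by formylation and Baeyer–Villiger oxidation. The benzoate ring then forms by cycloaddition. The lactone closes on desilylation and is opened at the end.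

Assumption: the open hydroxy acid as drawn (stereocentre = S by CIP) is wanted, not its phthalide; the sense of induction in the alkynylation follows the usual BINOL–Ti model ((S)-ligand attacks the Si face), so (R)-BINOL is used and the configuration is confirmed by Mosher analysis of the carbinol.

## Route

Step 1
Reactants: 1 olivetol (5-pentylbenzene-1,3-diol)
Product: 2 1,3-bis(benzyloxy)-5-pentylbenzene
Conditions: BnBr (2.3 equiv), K2CO3, DMF, 50 °C
Reagents that add atoms: benzyl bromide BrCc1ccccc1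
Why: Williamson ether synthesis (SN2 of both phenoxides on benzyl bromide); benzyl survives POCl3, peracid, LDA, 160 °C and HF and leaves at the end by neutral hydrogenolysis.

Step 2
Reactants: 2 1,3-bis(benzyloxy)-5-pentylbenzene
Product: 4 2,4-bis(benzyloxy)-6-pentylbenzaldehyde, via iminium chloride 3 (not isolated)
Conditions: POCl3, DMF, 0 → 70 °C; then ice-water
Reagents that add atoms: N,N-dimethylformamide CN(C)C=O; water O
Why: Vilsmeier–Haack formylation; the chloroiminium ion attacks the carbon para to one OBn and ortho to the other (next to the pentyl group) rather than the site crowded between two OBn groups, as is established for olivetol and orcinol diethers.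

Step 3
Reactants: 4 2,4-bis(benzyloxy)-6-pentylbenzaldehyde
Product: 6 2,4-bis(benzyloxy)-6-pentylphenol, via aryl formate 5 (not isolated)
Conditions: mCPBA (1.15 equiv), CH2Cl2, 0 °C → rt; NaHCO3 wash; then K2CO3 (cat.), MeOH, rt, Ar
Reagents that add atoms: mCPBA OOC(=O)c1cccc(Cl)c1
Why: Baeyer–Villiger (Dakin-type) oxidation; the electron-rich aryl group migrates in the Criegee adduct and the formate is methanolysed, which places the third oxygen exactly between OBn and pentyl.

Step 4
Reactants: 7 dimedone (5,5-dimethylcyclohexane-1,3-dione)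
Product: 8 3-chloro-5,5-dimethylcyclohex-2-en-1-one
Conditions: (COCl)2, DMF (cat.), CH2Cl2, 0 °C → rt
Reagents that add atoms: oxalyl chloride ClC(=O)C(=O)Cl
Why: Conversion of a vinylogous acid into its vinylogous acid chloride, driven by loss of CO, CO2 and HCl.

Step 5
Reactants: 6 2,4-bis(benzyloxy)-6-pentylphenol; 8 3-chloro-5,5-dimethylcyclohex-2-en-1-one
Product: 9 3-[2,4-bis(benzyloxy)-6-pentylphenoxy]-5,5-dimethylcyclohex-2-en-1-one
Conditions: K2CO3, DMF, 60 °C, Ar
Reagents that add atoms: none
Why: Vinylogous nucleophilic acyl substitution (addition–elimination on a β-chloroenone); the phenoxide has all ortho and para carbons blocked, so it attacks the open β-carbon through oxygen and expels chloride, forming the hindered aryl–O–C(sp2) bond without a metal.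

Step 6
Reactants: 9 3-[2,4-bis(benzyloxy)-6-pentylphenoxy]-5,5-dimethylcyclohex-2-en-1-one
Product: 11 tert-butyl({5-[2,4-bis(benzyloxy)-6-pentylphenoxy]-3,3-dimethylcyclohexa-1,5-dien-1-yl}oxy)dimethylsilane (a 1-aryloxy-3-TBSO-5,5-dimethylcyclohexa-1,3-diene), via lithium dienolate 10 (not isolated)
Conditions: LDA (1.1 equiv), THF, −78 °C; TBSCl, DMPU, −78 → 0 °C; cold NaHCO3 work-up, filtration through Et3N-deactivated silica
Reagents that add atoms: tert-butyldimethylsilyl chloride CC(C)(C)[Si](C)(C)Cl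
Why: Kinetic α'-deprotonation of a vinylogous ester (Stork–Danheiser regiochemistry) and O-silylation give the cross-conjugated 2-silyloxydiene, a cyclic Danishefsky-type diene, while LDA at −78 °C leaves the benzyl ethers and the γ-CH2 untouched.

Step 7
Reactants: 12 methyl propiolate; 13 pentanal
Product: 16 methyl (4S)-4-hydroxyoct-2-ynoate, via ethylzinc acetylide 14 (not isolated), via ethylzinc alkoxide 15 (not isolated)
Conditions: 12 (4 equiv), Et2Zn (4 equiv), (R)-BINOL (40 mol %), HMPA, CH2Cl2, rt, 16 h; Ti(OiPr)4 (50 mol %), 1 h; 13, rt; 1 M HCl quench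
Reagents that add atoms: none
Why: Catalytic asymmetric alkynylzinc addition to an aldehyde (BINOL–Ti Lewis acid, Lewis-base-assisted zincation at rt); the (R)-BINOLate–Ti complex directs attack to the Re face of pentanal and so sets the only stereocentre as (S).

Step 8
Reactants: 16 methyl (4S)-4-hydroxyoct-2-ynoate
Product: 17 methyl (4S)-4-[(tert-butyldimethylsilyl)oxy]oct-2-ynoate
Conditions: TBSOTf, 2,6-lutidine, CH2Cl2, 0 °C
Reagents that add atoms: tert-butyldimethylsilyl triflate CC(C)(C)[Si](C)(C)OS(=O)(=O)C(F)(F)F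
Why: O-silylation with a non-nucleophilic base avoids conjugate addition to the ynoate, leaves the C–O bond untouched so the configuration is retained, and removes the free OH that would protodesilylate the diene in step 9.

Step 9
Reactants: 11 the 1-aryloxy-3-TBSO-5,5-dimethylcyclohexa-1,3-diene; 17 methyl (4S)-4-[(tert-butyldimethylsilyl)oxy]oct-2-ynoate
Product: 19 methyl 2-[2,4-bis(benzyloxy)-6-pentylphenoxy]-4-[(tert-butyldimethylsilyl)oxy]-6-{(1S)-1-[(tert-butyldimethylsilyl)oxy]pentyl}benzoate, via bicyclo[2.2.2]octadiene adduct 18 (not isolated)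
Conditions: 17 (2.5 equiv), neat or minimal mesitylene, BHT (cat.), sealed tube, Ar, 160 °C, 36 h
Reagents that add atoms: none
Why: Proposed new method: an Alder–Rickert benzannulation (Diels–Alder then retro-Diels–Alder) with a 1-aryloxy diene, untested to my knowledge; the diene terminus β to both oxygen donors bonds to the electrophilic β-carbon of the ynoate and the OAr-bearing terminus bonds to the α-carbon, so ester, OAr, OTBS and side chain fall into the required 1,2,4,6-pattern; in adduct 18 the aryloxy group sits on a bridgehead and cannot be eliminated, so aromatisation can only occur by extrusion of isobutene, which keeps the ether; the closest known reactions are the thermal Alder–Rickert reactions of 1-methoxy- and dimedone-derived 1,3-bis(silyloxy)cyclohexa-1,3-dienes with 2-alkynoates to give resorcylates; the stereocentre is a spectator under these neutral conditions.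

Step 10
Reactants: 19 the bis-TBS methyl benzoate
Product: 21 (3S)-7-[2,4-bis(benzyloxy)-6-pentylphenoxy]-3-butyl-5-hydroxy-2-benzofuran-1(3H)-one, via hydroxy ester 20 (not isolated)
Conditions: 48% aq HF, MeCN, rt
Reagents that add atoms: none
Why: Fluoride-driven Si–O cleavage of both silyl ethers is followed by spontaneous 5-exo-trig lactonisation (intramolecular transesterification) of 20; only O–Si and acyl–O bonds change, so C3 stays (S), and the benzyl and diaryl ethers are inert to HF.

Step 11
Reactants: 21 (3S)-7-[2,4-bis(benzyloxy)-6-pentylphenoxy]-3-butyl-5-hydroxy-2-benzofuran-1(3H)-one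
Product: 22 (3S)-3-butyl-7-(2,4-dihydroxy-6-pentylphenoxy)-5-hydroxy-2-benzofuran-1(3H)-one
Conditions: H2 (1 atm), 10% Pd/C, EtOAc, rt
Reagents that add atoms: none
Why: Catalytic hydrogenolysis of the two benzyl aryl ethers; the lactone C3–O bond sits on an electron-poor benzylic position (ortho acyl, both ring oxygens meta) and 3-alkylphthalides survive Pd/C at 1 atm, so the stereocentre is kept.

Step 12
Reactants: 22 (3S)-3-butyl-7-(2,4-dihydroxy-6-pentylphenoxy)-5-hydroxy-2-benzofuran-1(3H)-one
Product: 24 2-(2,4-dihydroxy-6-pentylphenoxy)-4-hydroxy-6-[(1S)-1-hydroxypentyl]benzoic acid, via tetralithium salt 23 (not isolated)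
Conditions: LiOH (6 equiv), degassed THF–H2O, rt, Ar; then 1 M HCl to pH 3–4 at 0 °C, fast EtOAc extraction, evaporation below 20 °C
Reagents that add atoms: lithium hydroxide [Li+].[OH-]
Why: Saponification by acyl–oxygen cleavage (BAc2) does not touch the C–O bond of the stereocentre, and cold, mild acidification with fast isolation gives the free hydroxy acid before it relactonises, as is known for 2-(1-hydroxypentyl)benzoic acids.

## Compound list
1 | olivetol (5-pentylbenzene-1,3-diol) | CCCCCc1cc(O)cc(O)c1 | starting material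
2 | 1,3-bis(benzyloxy)-5-pentylbenzene | CCCCCc1cc(OCc2ccccc2)cc(OCc2ccccc2)c1 | intermediate
3 | [2,4-bis(benzyloxy)-6-pentylphenyl]methylidene(dimethyl)ammonium chloride (not isolated) | CCCCCc1cc(OCc2ccccc2)cc(OCc2ccccc2)c1C=[N+](C)C.[Cl-] | intermediate
4 | 2,4-bis(benzyloxy)-6-pentylbenzaldehyde | CCCCCc1cc(OCc2ccccc2)cc(OCc2ccccc2)c1C=O | intermediate
5 | 2,4-bis(benzyloxy)-6-pentylphenyl formate (not isolated) | CCCCCc1cc(OCc2ccccc2)cc(OCc2ccccc2)c1OC=O | intermediate
6 | 2,4-bis(benzyloxy)-6-pentylphenol | CCCCCc1cc(OCc2ccccc2)cc(OCc2ccccc2)c1O | intermediate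
7 | dimedone (5,5-dimethylcyclohexane-1,3-dione) | CC1(C)CC(=O)CC(=O)C1 | starting material
8 | 3-chloro-5,5-dimethylcyclohex-2-en-1-one | CC1(C)CC(Cl)=CC(=O)C1 | intermediate
9 | 3-[2,4-bis(benzyloxy)-6-pentylphenoxy]-5,5-dimethylcyclohex-2-en-1-one | CCCCCc1cc(OCc2ccccc2)cc(OCc2ccccc2)c1OC1=CC(=O)CC(C)(C)C1 | intermediate
10 | lithium 5-[2,4-bis(benzyloxy)-6-pentylphenoxy]-3,3-dimethylcyclohexa-1,5-dien-1-olate (not isolated) | [Li+].CCCCCc1cc(OCc2ccccc2)cc(OCc2ccccc2)c1OC1=CC([O-])=CC(C)(C)C1 | intermediate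
11 | tert-butyl({5-[2,4-bis(benzyloxy)-6-pentylphenoxy]-3,3-dimethylcyclohexa-1,5-dien-1-yl}oxy)dimethylsilane | CCCCCc1cc(OCc2ccccc2)cc(OCc2ccccc2)c1OC1=CC(O[Si](C)(C)C(C)(C)C)=CC(C)(C)C1 | intermediate
12 | methyl propiolate | C#CC(=O)OC | starting material
13 | pentanal | CCCCC=O | starting material
14 | ethyl(3-methoxy-3-oxoprop-1-yn-1-yl)zinc (not isolated) | CC[Zn]C#CC(=O)OC | intermediate
15 | ethylzinc alkoxide of methyl (4S)-4-hydroxyoct-2-ynoate (not isolated) | CCCC[C@H](O[Zn]CC)C#CC(=O)OC | intermediate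
16 | methyl (4S)-4-hydroxyoct-2-ynoate | CCCC[C@H](O)C#CC(=O)OC | intermediate
17 | methyl (4S)-4-[(tert-butyldimethylsilyl)oxy]oct-2-ynoate | CCCC[C@H](O[Si](C)(C)C(C)(C)C)C#CC(=O)OC | intermediate
18 | methyl 1-[2,4-bis(benzyloxy)-6-pentylphenoxy]-5-(TBSO)-8,8-dimethyl-3-[(1S)-1-(TBSO)pentyl]bicyclo[2.2.2]octa-2,5-diene-2-carboxylate, both bridgehead diastereomers (not isolated) | COC(=O)C1=C([C@@H](O[Si](C)(C)C(C)(C)C)CCCC)C2C(O[Si](C)(C)C(C)(C)C)=CC1(Oc3c(CCCCC)cc(OCc4ccccc4)cc3OCc3ccccc3)CC2(C)C | intermediate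
19 | methyl 2-[2,4-bis(benzyloxy)-6-pentylphenoxy]-4-(TBSO)-6-[(1S)-1-(TBSO)pentyl]benzoate | COC(=O)c1c(Oc2c(CCCCC)cc(OCc3ccccc3)cc2OCc2ccccc2)cc(O[Si](C)(C)C(C)(C)C)cc1[C@@H](O[Si](C)(C)C(C)(C)C)CCCC | intermediate
20 | methyl 2-[2,4-bis(benzyloxy)-6-pentylphenoxy]-4-hydroxy-6-[(1S)-1-hydroxypentyl]benzoate (not isolated) | COC(=O)c1c(Oc2c(CCCCC)cc(OCc3ccccc3)cc2OCc2ccccc2)cc(O)cc1[C@@H](O)CCCC | intermediate
21 | (3S)-7-[2,4-bis(benzyloxy)-6-pentylphenoxy]-3-butyl-5-hydroxy-2-benzofuran-1(3H)-one | CCCC[C@@H]1OC(=O)c2c(Oc3c(CCCCC)cc(OCc4ccccc4)cc3OCc3ccccc3)cc(O)cc21 | intermediate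
22 | (3S)-3-butyl-7-(2,4-dihydroxy-6-pentylphenoxy)-5-hydroxy-2-benzofuran-1(3H)-one | CCCC[C@@H]1OC(=O)c2c(Oc3c(CCCCC)cc(O)cc3O)cc(O)cc21 | intermediate
23 | tetralithium salt (carboxylate and three phenoxides) of the target (not isolated) | [Li+].[Li+].[Li+].[Li+].CCCCCc1cc([O-])cc([O-])c1Oc1cc([O-])cc([C@@H](O)CCCC)c1C([O-])=O | intermediate
24 | 2-(2,4-dihydroxy-6-pentylphenoxy)-4-hydroxy-6-[(1S)-1-hydroxypentyl]benzoic acid (CNP0272660.1) | CCCCCc1cc(O)cc(O)c1Oc1cc(O)cc([C@@H](O)CCCC)c1C(=O)O | target

## Step count and risks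
Total steps: 12. Longest linear sequence: 9 (steps 1, 2, 3, 5, 6, 9, 10, 11, 12 from olivetol).

**Step 9.** The aryloxy group is a weaker donor and a bulkier neighbour than OMe or OSiR3, and the ynoate carries a branched β-substituent. The cycloaddition may therefore stall, or 11 may decompose first.
- This fallback sets out from 7 and 17, uses 6 on the way, and comes back at 22. The ring is made from the proven all-silyloxy diene and the ether bond is made afterwards by cross-coupling.
- 7 is bis-silylated (TMSOTf, Et3N, Et2O) to 5,5-dimethyl-1,3-bis(trimethylsilyloxy)cyclohexa-1,3-diene F1.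
- Heating with 17 at 140 °C gives, after loss of isobutene, methyl 6-[(1S)-1-(tert-butyldimethylsilyloxy)pentyl]-2,4-bis(trimethylsilyloxy)benzoate F2.
- Aqueous HF in MeCN converts this into (3S)-3-butyl-5,7-dihydroxy-2-benzofuran-1(3H)-one F3.
- The non-chelated 5-OH is benzylated selectively (BnBr 1.05 equiv, K2CO3, acetone) to (3S)-5-(benzyloxy)-3-butyl-7-hydroxy-2-benzofuran-1(3H)-one F4.
- Tf2O and pyridine give (3S)-5-(benzyloxy)-3-butyl-1-oxo-1,3-dihydro-2-benzofuran-7-yl triflate F5.
- Pd-catalysed C–O coupling with 6 (Pd(OAc)2, t-BuXPhos, K3PO4, toluene, 100 °C) gives (3S)-5-(benzyloxy)-7-[2,4-bis(benzyloxy)-6-pentylphenoxy]-3-butyl-2-benzofuran-1(3H)-one F6.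
- Hydrogenolysis (H2, Pd/C, EtOAc) then gives 22.

**Step 7.** Linear enolisable aldehydes are the hardest substrates for this addition because of self-aldol reaction and ee erosion, and the sense of induction rests on a model.
- This fallback sets out from 12 and 13 and comes back at 16. The C–C bond is made first and the stereocentre is set second by reagent-controlled reduction.
- 12 is lithiated (LDA, THF, −78 °C) and added to 13 to give racemic methyl 4-hydroxyoct-2-ynoate F7.
- Dess–Martin oxidation gives methyl 4-oxooct-2-ynoate F8.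
- Midland reduction with (S)-Alpine-Borane, made from (−)-α-pinene and 9-BBN, gives 16. The (+)-pinene reagent is known to give (R)-propargylic alcohols.

**Step 12.** The free acid may relactonise to 22 during acidification or concentration.
- This fallback sets out from 21 and comes back at 24. It avoids acidification by releasing the acid under neutral hydrogenolysis.
- 21 is opened with NaOH (2.0 equiv, aq THF–MeOH) and evaporated to disodium 2-[2,4-bis(benzyloxy)-6-pentylphenoxy]-6-[(1S)-1-hydroxypentyl]-4-oxidobenzoate F9.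
- Alkylation with BnBr in DMF at rt gives benzyl 4-(benzyloxy)-2-[2,4-bis(benzyloxy)-6-pentylphenoxy]-6-[(1S)-1-hydroxypentyl]benzoate F10.
- All four benzyl groups are removed with H2, Pd/C in EtOAc, which gives 24 after filtration and cold evaporation.

## Further compounds
F1 | step 9 | 5,5-dimethyl-1,3-bis(trimethylsilyloxy)cyclohexa-1,3-diene | CC1(C)CC(O[Si](C)(C)C)=CC(O[Si](C)(C)C)=C1
F2 | step 9 | methyl 6-[(1S)-1-(tert-butyldimethylsilyloxy)pentyl]-2,4-bis(trimethylsilyloxy)benzoate | COC(=O)c1c(O[Si](C)(C)C)cc(O[Si](C)(C)C)cc1[C@@H](O[Si](C)(C)C(C)(C)C)CCCC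
F3 | step 9 | (3S)-3-butyl-5,7-dihydroxy-2-benzofuran-1(3H)-one | CCCC[C@@H]1OC(=O)c2c(O)cc(O)cc21
F4 | step 9 | (3S)-5-(benzyloxy)-3-butyl-7-hydroxy-2-benzofuran-1(3H)-one | CCCC[C@@H]1OC(=O)c2c(O)cc(OCc3ccccc3)cc21
F5 | step 9 | (3S)-5-(benzyloxy)-3-butyl-1-oxo-1,3-dihydro-2-benzofuran-7-yl triflate | CCCC[C@@H]1OC(=O)c2c(OS(=O)(=O)C(F)(F)F)cc(OCc3ccccc3)cc21
F6 | step 9 | (3S)-5-(benzyloxy)-7-[2,4-bis(benzyloxy)-6-pentylphenoxy]-3-butyl-2-benzofuran-1(3H)-one | CCCC[C@@H]1OC(=O)c2c(Oc3c(CCCCC)cc(OCc4ccccc4)cc3OCc3ccccc3)cc(OCc3ccccc3)cc21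
F7 | step 7 | racemic methyl 4-hydroxyoct-2-ynoate | CCCCC(O)C#CC(=O)OC
F8 | step 7 | methyl 4-oxooct-2-ynoate | CCCCC(=O)C#CC(=O)OC
F9 | step 12 | disodium 2-[2,4-bis(benzyloxy)-6-pentylphenoxy]-6-[(1S)-1-hydroxypentyl]-4-oxidobenzoate | [Na+].[Na+].CCCCCc1cc(OCc2ccccc2)cc(OCc2ccccc2)c1Oc1cc([O-])cc([C@@H](O)CCCC)c1C([O-])=O
F10 | step 12 | benzyl 4-(benzyloxy)-2-[2,4-bis(benzyloxy)-6-pentylphenoxy]-6-[(1S)-1-hydroxypentyl]benzoate | CCCCCc1cc(OCc2ccccc2)cc(OCc2ccccc2)c1Oc1cc(OCc2ccccc2)cc([C@@H](O)CCCC)c1C(=O)OCc1ccccc1
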